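**Plan**

1. Retrosynthetic cuts, in order: the four O–Si bonds (protection only); C2–C3 of ring C; the diazo group at C3 (back to an acetyl methyl); the O1–CH2 ether bond between a ring-A phenol and a ring-B benzyl alcohol; the two aryl–prenyl bonds.
2. Forward: the ring-A acetophenone (steps 1–3) and the ring-B benzyl alcohol (steps 4–6) are made separately and joined through O1 (step 7). The acetyl group becomes a diazoketone (step 8), ring C closes last (step 9), and desilylation gives the target (step 10).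
3. Enabling feature: C2 is both the carbon bonded to O1 and the benzylic carbon of the resorcinol-type ring B, so before closure it is an ArO–CH2–Ar methylene with a hydridic C–H. C3 is alpha to the C4 ketone on ring A and can be a keto-carbene carbon. The two lie 1,6 across C4–C4a–C8a–O1.
4. Stereochemistry: the only stereocenter, C2 (S), is set in step 9 by a chiral dirhodium tetracarboxylate that distinguishes the two enantiotopic methylene hydrogens. Nothing after it exposes C2 to base.
5. Prenyl regiochemistry: on ring A it follows from the para-Claisen–Cope mechanism (para to the oxygen that becomes O1); on ring B it follows from the position of bromine in the starting aldehyde.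

Key step: step 9

Assumption: which antipode of the dirhodium prolinate gives the 2S series cannot be assigned in advance. Both antipodes are accessible from L- and D-proline, and the one that a small-scale trial shows to give 2S is the one meant in step 9.
Abbreviation: TBS = tert-butyldimethylsilyl; prenyl = 3-methylbut-2-enyl.

**Step 1**
Reactants: 1 1-(2,4,6-trihydroxyphenyl)ethanone (phloroacetophenone)
Product: 2 1-[2,4-bis(TBS-oxy)-6-hydroxyphenyl]ethanone
Conditions: TBSCl (2.1 equiv), imidazole, DMF, 0 °C to rt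
Reagents that add atoms: tert-butyldimethylsilyl chloride, CC(C)(C)[Si](C)(C)Cl
Why: Silylation takes the para hydroxyl and one ortho hydroxyl, after which the last ortho hydroxyl is held in a hydrogen bond to the acetyl oxygen, so the reaction should stop at the bis-silyl ether.

**Step 2**
Reactants: 2 1-[2,4-bis(TBS-oxy)-6-hydroxyphenyl]ethanone
Product: 3 1-[2,4-bis(TBS-oxy)-6-(3-methylbut-2-enyloxy)phenyl]ethanone
Conditions: 3-methylbut-2-en-1-ol, PPh3, DIAD, THF, 0 °C to rt
Reagents that add atoms: 3-methylbut-2-en-1-ol (prenol), CC(C)=CCO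
Why: Mitsunobu reaction, in which the chelated but acidic phenol displaces triphenylphosphine oxide from the activated primary allylic alcohol by SN2 under neutral conditions, so the prenyl group should arrive unrearranged and the aryl silyl ethers should survive.

**Step 3**
Reactants: 3 1-[2,4-bis(TBS-oxy)-6-(3-methylbut-2-enyloxy)phenyl]ethanone
Product: 6 1-[2,4-bis(TBS-oxy)-6-hydroxy-3-(3-methylbut-2-enyl)phenyl]ethanone, via ortho-dienone 4 (not isolated), via para-dienone 5 (not isolated)
Conditions: N,N-diethylaniline, 195 °C, sealed tube, argon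
Reagents that add atoms: none
Why: Para-Claisen–Cope rearrangement, in which the aromatic Claisen shift to the only free ortho carbon gives dienone 4, whose crowded 1,1-dimethylallyl group should move on by a Cope shift to the para carbon (5) before enolisation, and tautomerisation then leaves a linear prenyl group between the two silyloxy groups and frees the hydroxyl that becomes O1.

**Step 4**
Reactants: 7 5-bromo-2,4-dihydroxybenzaldehyde
Product: 8 5-bromo-2,4-bis(TBS-oxy)benzaldehyde
Conditions: TBSCl (2.3 equiv), imidazole, DMF, rt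
Reagents that add atoms: tert-butyldimethylsilyl chloride, CC(C)(C)[Si](C)(C)Cl
Why: Standard silylation of both phenols with TBSCl and imidazole, which removes the acidic protons before the cross-coupling.

**Step 5**
Reactants: 8 5-bromo-2,4-bis(TBS-oxy)benzaldehyde
Product: 9 2,4-bis(TBS-oxy)-5-(3-methylbut-2-enyl)benzaldehyde
Conditions: tributyl(3-methylbut-2-enyl)stannane, Pd(PPh3)4 (5 mol %), DMF, 95 °C
Reagents that add atoms: tributyl(3-methylbut-2-enyl)stannane, CCCC[Sn](CCCC)(CCCC)CC=C(C)C
Why: Stille coupling, in which zerovalent palladium inserts into the aryl–Br bond, the prenyl group is transferred from tin and reductive elimination at the less hindered allyl terminus should give the linear prenyl arene at the carbon that carried bromine.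

**Step 6**
Reactants: 9 2,4-bis(TBS-oxy)-5-(3-methylbut-2-enyl)benzaldehyde
Product: 10 [2,4-bis(TBS-oxy)-5-(3-methylbut-2-enyl)phenyl]methanol
Conditions: DIBAL-H, CH2Cl2, −78 °C; Rochelle salt work-up
Reagents that add atoms: none
Why: Hydride reduction of the aldehyde at low temperature, where the aluminium alkoxide formed is too weak a nucleophile to take over the neighbouring silyl group.

**Step 7**
Reactants: 6 1-[2,4-bis(TBS-oxy)-6-hydroxy-3-(3-methylbut-2-enyl)phenyl]ethanone; 10 [2,4-bis(TBS-oxy)-5-(3-methylbut-2-enyl)phenyl]methanol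
Product: 11 1-[2-{[2,4-bis(TBS-oxy)-5-(3-methylbut-2-enyl)phenyl]methoxy}-4,6-bis(TBS-oxy)-5-(3-methylbut-2-enyl)phenyl]ethanone
Conditions: PPh3, DIAD, THF, 0 °C to rt
Reagents that add atoms: none
Why: Mitsunobu etherification, in which the hydrogen-bonded phenol of 6 displaces triphenylphosphine oxide from the activated primary benzylic alcohol 10, which should give the ArO–CH2–Ar ether under neutral conditions that spare the silyl ethers.

**Step 8**
Reactants: 11 1-[2-{[2,4-bis(TBS-oxy)-5-(3-methylbut-2-enyl)phenyl]methoxy}-4,6-bis(TBS-oxy)-5-(3-methylbut-2-enyl)phenyl]ethanone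
Product: 13 2-diazo-1-[2-{[2,4-bis(TBS-oxy)-5-(3-methylbut-2-enyl)phenyl]methoxy}-4,6-bis(TBS-oxy)-5-(3-methylbut-2-enyl)phenyl]ethanone, via trifluoroacetyl diketone 12 (not isolated)
Conditions: LiHMDS, THF, −78 °C; CF3CO2CH2CF3; aq. HCl quench; then MsN3, Et3N, H2O, MeCN, rt
Reagents that add atoms: methanesulfonyl azide, CS(=O)(=O)N=[N+]=[N-] (the two nitrogens of the diazo group); 2,2,2-trifluoroethyl trifluoroacetate, O=C(OCC(F)(F)F)C(F)(F)F (the trifluoroacetyl group of 12 only, lost again before 13)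
Why: Detrifluoroacetylative diazo transfer (Regitz type), in which the kinetic lithium enolate of the methyl ketone is C-acylated by the trifluoroacetate ester and the resulting 1,3-diketone 12 takes the diazo group from mesyl azide with loss of the trifluoroacetyl group as its sulfonamide.

**Step 9**
Reactants: 13 2-diazo-1-[2-{[2,4-bis(TBS-oxy)-5-(3-methylbut-2-enyl)phenyl]methoxy}-4,6-bis(TBS-oxy)-5-(3-methylbut-2-enyl)phenyl]ethanone
Product: 14 (2S)-2-[2,4-bis(TBS-oxy)-5-(3-methylbut-2-enyl)phenyl]-5,7-bis(TBS-oxy)-6-(3-methylbut-2-enyl)-2,3-dihydrochromen-4-one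
Conditions: Rh2(S-BSP)4 or Rh2(R-BSP)4 (dirhodium tetrakis[N-(benzenesulfonyl)prolinate], antipode as in the assumption, 2 mol %), CH2Cl2, 4 Å sieves, slow addition of 13 to high dilution, 0 °C to rt
Reagents that add atoms: none
Why: The dirhodium carboxylate expels N2 from 13 to give an electrophilic keto-carbenoid at the future C3, which inserts through a concerted, hydride-transfer-like three-centre transition state into one C–H of the ArO–CH2–Ar methylene and so makes C2–C3. The closest known reaction type is the enantioselective dirhodium-carboxylate-catalysed C–H insertion of ortho-alkoxyaryl diazoketones alpha to the ether oxygen, which gives 2-substituted chroman-4-ones. Ring C closes as a 1,6 C–H insertion through a six-membered transition state (carbenoid carbon, C4, C4a, C8a, O1, C2); no 1,5 C–H exists because the fifth atom is oxygen on both sides of the acyl group. C2 is the only new stereocenter and is set by catalyst control, the chiral prolinate ligands distinguishing the two enantiotopic hydrogens of the OCH2 group. The step needs chemoselectivity over oxonium ylide formation at O1 with [1,2]-benzyl shift, over Buchner addition to ring B and over cyclopropanation of the prenyl groups. This should be secured because the C–H is doubly activated (alpha to O1 and benzylic to ring B with ortho and para silyloxy donors), O1 is a weakly basic aryl ether oxygen conjugated to the acylated ring, the other ortho oxygen carries a silyl group with no alpha C–H, the ring-A prenyl group is meta to the acyl carbon and cannot be reached, and slow addition at high dilution suppresses intermolecular reaction.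

**Step 10**
Reactants: 14 (2S)-2-[2,4-bis(TBS-oxy)-5-(3-methylbut-2-enyl)phenyl]-5,7-bis(TBS-oxy)-6-(3-methylbut-2-enyl)-2,3-dihydrochromen-4-one
Product: 15 (2S)-2-[2,4-dihydroxy-5-(3-methylbut-2-enyl)phenyl]-5,7-dihydroxy-6-(3-methylbut-2-enyl)-2,3-dihydrochromen-4-one
Conditions: TBAF (4.4 equiv), AcOH (4.4 equiv), THF, 0 °C
Reagents that add atoms: none
Why: Fluoride-mediated cleavage of the four aryl silyl ethers, buffered with acetic acid so that neither base-induced opening of ring C to the chalcone (racemisation at C2) nor acid-induced cyclisation of a prenyl group onto a neighbouring phenol should occur.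

**Compound list**

1 | 1-(2,4,6-trihydroxyphenyl)ethanone | CC(=O)c1c(O)cc(O)cc1O | starting material
2 | 1-[2,4-bis(TBS-oxy)-6-hydroxyphenyl]ethanone | CC(=O)c1c(O)cc(O[Si](C)(C)C(C)(C)C)cc1O[Si](C)(C)C(C)(C)C | intermediate
3 | 1-[2,4-bis(TBS-oxy)-6-(3-methylbut-2-enyloxy)phenyl]ethanone | CC(=O)c1c(OCC=C(C)C)cc(O[Si](C)(C)C(C)(C)C)cc1O[Si](C)(C)C(C)(C)C | intermediate
4 | 2-acetyl-3,5-bis(TBS-oxy)-6-(2-methylbut-3-en-2-yl)cyclohexa-2,4-dien-1-one (ortho-dienone, racemic) | CC(=O)C1=C(O[Si](C)(C)C(C)(C)C)C=C(O[Si](C)(C)C(C)(C)C)C(C(C)(C)C=C)C1=O | intermediate (not isolated)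
5 | 2-acetyl-3,5-bis(TBS-oxy)-4-(3-methylbut-2-enyl)cyclohexa-2,5-dien-1-one (para-dienone) | CC(=O)C1=C(O[Si](C)(C)C(C)(C)C)C(CC=C(C)C)C(O[Si](C)(C)C(C)(C)C)=CC1=O | intermediate (not isolated)
6 | 1-[2,4-bis(TBS-oxy)-6-hydroxy-3-(3-methylbut-2-enyl)phenyl]ethanone | CC(=O)c1c(O)cc(O[Si](C)(C)C(C)(C)C)c(CC=C(C)C)c1O[Si](C)(C)C(C)(C)C | intermediate
7 | 5-bromo-2,4-dihydroxybenzaldehyde | O=Cc1cc(Br)c(O)cc1O | starting material
8 | 5-bromo-2,4-bis(TBS-oxy)benzaldehyde | O=Cc1cc(Br)c(O[Si](C)(C)C(C)(C)C)cc1O[Si](C)(C)C(C)(C)C | intermediate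
9 | 2,4-bis(TBS-oxy)-5-(3-methylbut-2-enyl)benzaldehyde | O=Cc1cc(CC=C(C)C)c(O[Si](C)(C)C(C)(C)C)cc1O[Si](C)(C)C(C)(C)C | intermediate
10 | [2,4-bis(TBS-oxy)-5-(3-methylbut-2-enyl)phenyl]methanol | OCc1cc(CC=C(C)C)c(O[Si](C)(C)C(C)(C)C)cc1O[Si](C)(C)C(C)(C)C | intermediate
11 | 1-[2-{[2,4-bis(TBS-oxy)-5-(3-methylbut-2-enyl)phenyl]methoxy}-4,6-bis(TBS-oxy)-5-(3-methylbut-2-enyl)phenyl]ethanone | CC(=O)c1c(OCc2cc(CC=C(C)C)c(O[Si](C)(C)C(C)(C)C)cc2O[Si](C)(C)C(C)(C)C)cc(O[Si](C)(C)C(C)(C)C)c(CC=C(C)C)c1O[Si](C)(C)C(C)(C)C | intermediate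
12 | 1-[2-{[2,4-bis(TBS-oxy)-5-(3-methylbut-2-enyl)phenyl]methoxy}-4,6-bis(TBS-oxy)-5-(3-methylbut-2-enyl)phenyl]-4,4,4-trifluorobutane-1,3-dione | O=C(CC(=O)c1c(OCc2cc(CC=C(C)C)c(O[Si](C)(C)C(C)(C)C)cc2O[Si](C)(C)C(C)(C)C)cc(O[Si](C)(C)C(C)(C)C)c(CC=C(C)C)c1O[Si](C)(C)C(C)(C)C)C(F)(F)F | intermediate (not isolated)
13 | 2-diazo-1-[2-{[2,4-bis(TBS-oxy)-5-(3-methylbut-2-enyl)phenyl]methoxy}-4,6-bis(TBS-oxy)-5-(3-methylbut-2-enyl)phenyl]ethanone | [N-]=[N+]=CC(=O)c1c(OCc2cc(CC=C(C)C)c(O[Si](C)(C)C(C)(C)C)cc2O[Si](C)(C)C(C)(C)C)cc(O[Si](C)(C)C(C)(C)C)c(CC=C(C)C)c1O[Si](C)(C)C(C)(C)C | intermediate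
14 | (2S)-2-[2,4-bis(TBS-oxy)-5-(3-methylbut-2-enyl)phenyl]-5,7-bis(TBS-oxy)-6-(3-methylbut-2-enyl)-2,3-dihydrochromen-4-one | CC(C)=CCc1cc([C@@H]2CC(=O)c3c(cc(O[Si](C)(C)C(C)(C)C)c(CC=C(C)C)c3O[Si](C)(C)C(C)(C)C)O2)c(O[Si](C)(C)C(C)(C)C)cc1O[Si](C)(C)C(C)(C)C | intermediate
15 | (2S)-2-[2,4-dihydroxy-5-(3-methylbut-2-enyl)phenyl]-5,7-dihydroxy-6-(3-methylbut-2-enyl)-2,3-dihydrochromen-4-one | CC(C)=CCc1cc([C@@H]2CC(=O)c3c(cc(O)c(CC=C(C)C)c3O)O2)c(O)cc1O | target

Total step count: 10
Longest linear sequence: 7 steps (steps 1, 2, 3, 7, 8, 9, 10; the ring-B branch through steps 4, 5, 6 is equally long)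

**Steps most likely to fail**

1. Step 9. Attack of the O1 lone pair on the carbenoid (five-membered oxonium ylide) followed by [1,2]-shift of the electron-rich benzyl group may outrun C–H insertion, and a keto-carbenoid without a donor group may discriminate poorly between the two enantiotopic hydrogens. The fallback closes ring C at O1–C2 instead and obtains C2 by resolution. It sets out from 6 and 9. These are condensed with pyrrolidine in toluene over molecular sieves (Kabbe-type condensation), which should pass through the 2'-hydroxychalcone F1 and close by oxa-Michael addition to the racemic tetrasilyl flavanone F2. Kinetic resolution of F2 by asymmetric transfer hydrogenation follows, with RhCl(Cp*)(TsDPEN) in the antipode that reduces the 2R ketone, HCO2H/Et3N, EtOAc. This should convert the 2R enantiomer into the (2R,4R)-cis-flavan-4-ol F3 and leave the 2S ketone, which is separated by chromatography. The fallback comes back to the route at 14.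

2. Step 3. Enolisation of the ortho-dienone before the Cope shift would give the 1,1-dimethylallyl isomer, and the silyl ethers may migrate or be lost at 195 °C. The fallback relies on the innate order of reactivity of the three hydroxyls instead of a sigmatropic shift. It sets out from 1. C-prenylation with prenyl bromide and DBU in THF should give 2,4,6-trihydroxy-3-prenylacetophenone F4. One equivalent of TBSCl with imidazole should silylate the non-chelated para hydroxyl to give the mono-silyl ether F5. Mitsunobu etherification with 10 (PPh3, DIAD) should take the less hindered of the two chelated hydroxyls to give the phenol ether F6. Silylation of the last hydroxyl (TBSCl, imidazole, DMF, 50 °C) comes back to the route at 11.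

3. Step 8. The ortho silyl group may transfer from the aryl oxygen to the lithium enolate oxygen, and C-acylation of the hindered enolate may be incomplete. The fallback avoids any enolate. It sets out from 11, which is heated with N,N-dimethylformamide dimethyl acetal in toluene at 100 °C to give the enaminone F7. Diazo transfer from mesyl azide to the enaminone in MeCN at rt, with loss of the sulfonyl formamidine, comes back to the route at 13.

**Further compounds**

F1 | step 9 | (E)-1-[2,4-bis(TBS-oxy)-6-hydroxy-3-(3-methylbut-2-enyl)phenyl]-3-[2,4-bis(TBS-oxy)-5-(3-methylbut-2-enyl)phenyl]prop-2-en-1-one | O=C(/C=C/c1cc(CC=C(C)C)c(O[Si](C)(C)C(C)(C)C)cc1O[Si](C)(C)C(C)(C)C)c1c(O)cc(O[Si](C)(C)C(C)(C)C)c(CC=C(C)C)c1O[Si](C)(C)C(C)(C)C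
F2 | step 9 | racemic 2-[2,4-bis(TBS-oxy)-5-(3-methylbut-2-enyl)phenyl]-5,7-bis(TBS-oxy)-6-(3-methylbut-2-enyl)-2,3-dihydrochromen-4-one | CC(C)=CCc1cc(C2CC(=O)c3c(cc(O[Si](C)(C)C(C)(C)C)c(CC=C(C)C)c3O[Si](C)(C)C(C)(C)C)O2)c(O[Si](C)(C)C(C)(C)C)cc1O[Si](C)(C)C(C)(C)C
F3 | step 9 | (2R,4R)-2-[2,4-bis(TBS-oxy)-5-(3-methylbut-2-enyl)phenyl]-5,7-bis(TBS-oxy)-6-(3-methylbut-2-enyl)-3,4-dihydro-2H-chromen-4-ol | CC(C)=CCc1cc([C@H]2C[C@@H](O)c3c(cc(O[Si](C)(C)C(C)(C)C)c(CC=C(C)C)c3O[Si](C)(C)C(C)(C)C)O2)c(O[Si](C)(C)C(C)(C)C)cc1O[Si](C)(C)C(C)(C)C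
F4 | step 3 | 1-[2,4,6-trihydroxy-3-(3-methylbut-2-enyl)phenyl]ethanone | CC(=O)c1c(O)cc(O)c(CC=C(C)C)c1O
F5 | step 3 | 1-[4-(TBS-oxy)-2,6-dihydroxy-3-(3-methylbut-2-enyl)phenyl]ethanone | CC(=O)c1c(O)cc(O[Si](C)(C)C(C)(C)C)c(CC=C(C)C)c1O
F6 | step 3 | 1-[2-{[2,4-bis(TBS-oxy)-5-(3-methylbut-2-enyl)phenyl]methoxy}-4-(TBS-oxy)-6-hydroxy-5-(3-methylbut-2-enyl)phenyl]ethanone | CC(=O)c1c(OCc2cc(CC=C(C)C)c(O[Si](C)(C)C(C)(C)C)cc2O[Si](C)(C)C(C)(C)C)cc(O[Si](C)(C)C(C)(C)C)c(CC=C(C)C)c1O
F7 | step 8 | (E)-3-(dimethylamino)-1-[2-{[2,4-bis(TBS-oxy)-5-(3-methylbut-2-enyl)phenyl]methoxy}-4,6-bis(TBS-oxy)-5-(3-methylbut-2-enyl)phenyl]prop-2-en-1-one | CN(C)/C=C/C(=O)c1c(OCc2cc(CC=C(C)C)c(O[Si](C)(C)C(C)(C)C)cc2O[Si](C)(C)C(C)(C)C)cc(O[Si](C)(C)C(C)(C)C)c(CC=C(C)C)c1O[Si](C)(C)C(C)(C)C
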